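## The problem

Ampelopsin B is a resveratrol dimer in which two resorcinol rings are tied together twice. The labels used below are: Ca = the ArCH carbon of the seven-membered ring, Cb = its CH2, Cc = the CH shared by that ring and the dihydrofuran, Cd = the ArCH–O carbon, ring A = the arene fused to the dihydrofuran, ring B = the other fused arene.

Ring A carries the 2,3-dihydrofuran (O, Cd, Cc) on one edge. On the neighbouring edge it carries a seven-membered carbocycle made of Ca, Cb, two ring A carbons, Cc and two ring B carbons. The carbocycle holds no heteroatom or carbonyl group, so its closing bond must be a C–C bond flanked only by arenes.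

There are three stereocentres. Cc and Cd are adjacent and trans; Ca sits 1,3 to Cc across ring B. Cd can be corrected after the event, because acid opens the benzylic Cd–O bond reversibly and recloses it to the more stable trans isomer. Ca has no such path, so Cc has to be set in the absolute sense and then made to control Ca.

The five phenols are electron-rich and oxidisable and must stay masked until the end. The Cd–O bond and any diarylmethyl C–O bond ionise in acid, so strong acid may be used only where ionisation is the aim.

The enabling feature is the position of Ca between a 4-oxyphenyl group and ring B, whose two oxygens are ortho and para to it. A cation at Ca is held by three donors and has no β-hydrogen to lose. Cb is the benzylic carbon of ring A and can be made nucleophilic as the α-carbon of an arylacetaldehyde.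

## Retrosynthesis

**23 to 22.** The five phenolic O–H bonds are traced back to O–CH3 bonds, giving pentamethyl ether 22. Methyl ethers are small enough for the crowded ketone chemistry, inert to aryllithiums, hydrazine, carbenes and hot rhodium, and still donating enough to support the Ca cation. Benzyl ethers would offer extra C–H insertion sites, and silyl ethers would not survive the organolithium and acid steps. The forward step must cleave five ethers without opening the dihydrofuran for good.

**22 to 21.** A formyl group is added to Cb (the Cb–CHO bond), giving aldehyde 21. The formyl group is what makes Cb a nucleophile under acidic, cation-compatible conditions. An ester or nitrile there would need base-generated enolates, which cannot coexist with a carbocation. The forward step is a decarbonylation that must leave the adjacent Ca centre alone.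

**21 to 19.** The Ca–Cb bond is cut. This is the only bond of the carbocycle whose two ends can be given complementary polarity without touching an arene: Ca as a diarylmethyl cation, Cb as an enamine carbon. The neighbouring Ca–ring B cut (a Friedel–Crafts closure from a stilbene) would need a free electron-rich styrene and leaves the ring position to chance. Precursor 19 has one ring and two stereocentres fewer, and its carbinol centre need not be controlled. The forward reaction must ionise Ca and not Cd, close a seven-membered ring, and let Cc choose the face of the cation.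

**19 to 18 to 17, then 17 to 14 + 15.** The aldehyde is taken back to the primary alcohol of diol 18 and this to silyl ether 17, so the sensitive arylacetaldehyde exists for one step only. The Ca–ring B bond of 17 is then cut to aryl bromide 14 and 4-methoxybenzaldehyde 15 (via aryllithium 16). Bromine is the smallest placeholder for Ca; a carbinol brought in earlier would be a third bulky ortho group at the ketone stage and an oxygen trap for the carbene. The forward oxidation must take the primary alcohol and spare the diarylmethanol.

**14 to 13 to 12 to 11.** Trans isomer 14 comes from its Cd epimer 13. The Cc–Cd bond of 13 is cut to diaryldiazomethane 12, and this to hydrazone 11. The cut turns the stereogenic diarylmethine Cc into a ketone-derived carbon, so both ring stereocentres vanish in one operation. A Cd–O closure by ionisation would instead leave Cc racemic. The forward step needs catalyst control at Cc and insertion into the 4-methoxybenzylic C–H in preference to every other C–H.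

**11 to 10 to 8 + 9, and 8 to 7.** Hydrazone 11 comes from ketone 10. The O–CH2 bond of 10 is cut to phenol 8 and 4-methoxybenzyl chloride 9, which delivers Cd and its aryl group in one piece. Phenol 8 comes from tetramethyl ether 7 by cleaving the one methoxy group ortho to the ketone; chelation singles it out among four.

**7 to 6 to 3 + 4, and 3 to 2 to 1.** Ketone 7 comes from carbinol 6. The Cc–ring A bond of 6 is cut to aryl bromide 3 (reacting as aryllithium 5) and 2-bromo-3,5-dimethoxybenzaldehyde 4. A Friedel–Crafts acylation would leave the choice between two ring positions open; the bromine of 3 fixes it. Bromide 3 comes from 2-(3,5-dimethoxyphenyl)ethanol 1 by ring bromination (2) and silylation. Compounds 1, 4, 9 and 15 are catalogue chemicals.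

## Roads not taken

Alternative 1: Three bonds of ring B are cut at once: the ring-fusion bond and the two bonds to an added two-carbon unit. In the forward direction Cp*RuCl(cod) would join diyne A1 (ethynyl on Cc, silyloxyethynyl on Ca) with ethoxyacetylene A2 to give A3, closing ring B and the carbocycle together.
- Merits: it builds an arene and the seven-membered ring in one step, leaves no vestigial formyl group, and delivers ring B with two different ether groups. In these respects it is better than the chosen plan.
- Weak points: A1 needs Ca and Cc already set as two separate propargylic stereocentres, and the Cc–H of A1 is propargylic, benzylic and β to oxygen, so it is prone to isomerisation or elimination. The silyl ynol ether is fragile. The tether makes a seven-membered ring, a poor case for cyclotrimerisation. A2 can insert in two orientations, and only one puts the ethoxy group meta to the silyloxy group.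
- Comparison: the chosen plan forms one bond where this forms three, but it asks one selectivity question (the face of Ca), uses arenes that carry all oxygens from the start, and lets Cc control Ca.

Alternative 2: The two C–O bonds of the remote phenols (one on ring A, one on ring B) are cut. In the forward direction [Ir(OMe)(cod)]2 with 4,4'-di-tert-butyl-2,2'-bipyridine and a diboron reagent would borylate the two C–H bonds of bis-deoxy pentacycle A4 that have no ortho neighbour, and H2O2/NaOH in the same pot would give diphenol A5.
- Merits: the steric rule of the borylation fits both positions, the earlier arenes become simpler, and the selective mono-demethylation of the chosen route would be unnecessary. It would also be the better road to analogues.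
- Weak points: it solves none of the skeletal or stereochemical problems, since A4 still needs the carbocycle and three stereocentres. Removing the oxygens removes the ortho and para donors of ring B that make Ca ionisable, so any cation-based closure on the way to A4 becomes harder. The two anisyl rings and over-borylation compete on precious late material, and a demethylation is still needed afterwards.
- Comparison: the chosen plan carries the oxygens at no cost in steps and uses them as the donors of the key step.

Alternative 3: The two bonds from ring B to Cc and to Ca are cut, contracting the carbocycle to an indanone. In the forward direction CsF would release aryne A8 from silylaryl triflate A7. The β-keto ester carbon of 2-indanone A6 would add to the aryne carbon remote from the flanking methoxy group, the aryl anion would attack the ketone, and fragmentation would expand the ring to dibenzosuberone A9.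
- Merits: it reaches the tricyclic carbon framework in far fewer steps than the chosen plan, which spends twelve steps before the carbocycle closes. The regiochemistry of the aryne addition is well founded.
- Weak points: A9 is racemic, with Cc epimerisable between an ester and two arenes. Ca is a ketone that must still receive its aryl group and lose its oxygen with control relative to Cc. The dihydrofuran must then be built from the ester, including a selective demethylation on ring A. No element sets the absolute configuration.
- Comparison: the chosen plan sets Cc by catalyst before the ring closure and uses it to control Ca, so no late-stage resolution or stereochemical repair is needed.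

Key step: step 13

Assumption 1: the enantiomer of Rh2(PTAD)4 that gives (3R)-13 is used in step 8.

Assumption 2: the insertion of step 8 is taken to give mainly the 2,3-cis isomer, as concerted insertions of diaryl carbenes into benzylic ether C–H bonds usually do; any trans isomer formed directly is carried along, because step 9 converges both.

## Route

Step 1
Reactants: 1 2-(3,5-dimethoxyphenyl)ethanol
Product: 2 2-(2-bromo-3,5-dimethoxyphenyl)ethanol
Conditions: NBS, MeCN, 0 °C to rt
Reagents that add atoms: N-bromosuccinimide, O=C1CCC(=O)N1Br
Why: Electrophilic aromatic bromination; in 5-alkylresorcinol dimethyl ethers the position ortho to the alkyl group and para to a methoxy group is brominated in preference to the more hindered position between the two methoxy groups, so the bromine marks the future Cc attachment site.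

Step 2
Reactants: 2 2-(2-bromo-3,5-dimethoxyphenyl)ethanol
Product: 3 tert-butyl[2-(2-bromo-3,5-dimethoxyphenyl)ethoxy]diphenylsilane
Conditions: TBDPSCl, imidazole, DMF, rt
Reagents that add atoms: tert-butyl(chloro)diphenylsilane, CC(C)(C)[Si](Cl)(c1ccccc1)c1ccccc1
Why: Silyl ether formation; the tert-butyldiphenylsilyl group is chosen because it should survive aryllithiums at −78 °C, BCl3 at low temperature, hydrazine and TFA, and it leaves with fluoride when the alcohol is needed.

Step 3
Reactants: 3 tert-butyl[2-(2-bromo-3,5-dimethoxyphenyl)ethoxy]diphenylsilane; 4 2-bromo-3,5-dimethoxybenzaldehyde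
Product: 6 (2-bromo-3,5-dimethoxyphenyl){2-[2-(tert-butyldiphenylsilyloxy)ethyl]-4,6-dimethoxyphenyl}methanol (racemic), via aryllithium 5 (not isolated)
Conditions: n-BuLi, THF, −78 °C; then 4, −78 to 0 °C; H2O
Reagents that add atoms: none
Why: Bromine–lithium exchange followed by 1,2-addition of the aryllithium to the aldehyde forms the Cc–ring A bond at the position fixed by the bromine; addition to the formyl group is far faster than halogen exchange with the bromide of 4, and the new carbinol centre is removed in the next step.

Step 4
Reactants: 6 (2-bromo-3,5-dimethoxyphenyl){2-[2-(tert-butyldiphenylsilyloxy)ethyl]-4,6-dimethoxyphenyl}methanol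
Product: 7 (2-bromo-3,5-dimethoxyphenyl){2-[2-(tert-butyldiphenylsilyloxy)ethyl]-4,6-dimethoxyphenyl}methanone
Conditions: Dess–Martin periodinane, CH2Cl2, rt
Reagents that add atoms: none
Why: Dess–Martin oxidation of a hindered diarylmethanol to the benzophenone under neutral conditions that leave the silyl ether and the aryl bromide untouched.

Step 5
Reactants: 7 (2-bromo-3,5-dimethoxyphenyl){2-[2-(tert-butyldiphenylsilyloxy)ethyl]-4,6-dimethoxyphenyl}methanone
Product: 8 (2-bromo-3,5-dimethoxyphenyl){2-[2-(tert-butyldiphenylsilyloxy)ethyl]-6-hydroxy-4-methoxyphenyl}methanone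
Conditions: BCl3, CH2Cl2, −78 to 0 °C; aq. NaHCO3
Reagents that add atoms: none
Why: Chelation-directed ether cleavage; BCl3 bound to the ketone oxygen reaches only the methoxy group ortho to the carbonyl on ring A, while the para methoxy group and the two ring B methoxy groups (meta to the carbonyl) cannot form the six-membered chelate; the primary tert-butyldiphenylsilyl ether should hold at this temperature.

Step 6
Reactants: 8 (2-bromo-3,5-dimethoxyphenyl){2-[2-(tert-butyldiphenylsilyloxy)ethyl]-6-hydroxy-4-methoxyphenyl}methanone; 9 4-methoxybenzyl chloride
Product: 10 (2-bromo-3,5-dimethoxyphenyl){2-[2-(tert-butyldiphenylsilyloxy)ethyl]-4-methoxy-6-(4-methoxybenzyloxy)phenyl}methanone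
Conditions: K2CO3, Bu4NI (cat.), DMF, 50 °C
Reagents that add atoms: none
Why: Williamson ether synthesis on the phenoxide; it brings in Cd together with its aryl group and places the C–H bond that the carbene will attack five atoms from the ketone carbon.

Step 7
Reactants: 10 (2-bromo-3,5-dimethoxyphenyl){2-[2-(tert-butyldiphenylsilyloxy)ethyl]-4-methoxy-6-(4-methoxybenzyloxy)phenyl}methanone
Product: 11 hydrazone of ketone 10 (E/Z mixture)
Conditions: N2H4 (excess), AcOH (cat.), EtOH, reflux (n-BuOH, 120 °C if slow)
Reagents that add atoms: hydrazine, NN
Why: Hydrazone condensation; the ketone has three ortho substituents, so excess hydrazine, acid catalysis and heat are planned, and the aryl bromide, silyl ether and benzyl ether are inert to hydrazine.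

Step 8
Reactants: 11 hydrazone of ketone 10
Product: 13 tert-butyl{2-[(2R,3R)-3-(2-bromo-3,5-dimethoxyphenyl)-6-methoxy-2-(4-methoxyphenyl)-2,3-dihydro-1-benzofuran-4-yl]ethoxy}diphenylsilane (2,3-cis), via diaryldiazomethane 12 (not isolated)
Conditions: MnO2, MeCN, 0 °C to rt; filter; Rh2(PTAD)4 (1 mol%, catalyst enantiomer chosen to give the 3R product), MeCN, 0 °C
Reagents that add atoms: none
Why: MnO2 oxidises the hydrazone to the diaryldiazomethane, and the chiral dirhodium tetracarboxylate turns it into a donor/donor carbene that inserts into the 4-methoxybenzylic C–H bond through a five-membered transition state, a reaction known for 2-benzyloxybenzophenone hydrazones; the catalyst sets Cc (and, in the concerted insertion, Cd) and the methylene between the ether oxygen and the anisyl ring is the most hydridic C–H within reach. The only other C–H in five-membered range is the CH2 next to the silyloxy group, which is less activated and shielded by the bulky silyl group.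

Step 9
Reactants: 13 tert-butyl{2-[(2R,3R)-3-(2-bromo-3,5-dimethoxyphenyl)-6-methoxy-2-(4-methoxyphenyl)-2,3-dihydro-1-benzofuran-4-yl]ethoxy}diphenylsilane
Product: 14 tert-butyl{2-[(2S,3R)-3-(2-bromo-3,5-dimethoxyphenyl)-6-methoxy-2-(4-methoxyphenyl)-2,3-dihydro-1-benzofuran-4-yl]ethoxy}diphenylsilane (2,3-trans)
Conditions: TFA, CH2Cl2, 0 °C
Reagents that add atoms: none
Why: Acid-mediated epimerisation at C2 (Cd) through reversible ionisation of the benzylic C–O bond to a 4-methoxybenzyl cation and reclosure to the more stable trans isomer; Cc is not touched as long as reclosure by the tethered phenol outruns proton loss from the open cation, and the silyl ether and aryl bromide are stable to TFA.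

Step 10
Reactants: 14 tert-butyl{2-[(2S,3R)-3-(2-bromo-3,5-dimethoxyphenyl)-6-methoxy-2-(4-methoxyphenyl)-2,3-dihydro-1-benzofuran-4-yl]ethoxy}diphenylsilane; 15 4-methoxybenzaldehyde
Product: 17 {2-[(2S,3S)-4-[2-(tert-butyldiphenylsilyloxy)ethyl]-6-methoxy-2-(4-methoxyphenyl)-2,3-dihydro-1-benzofuran-3-yl]-4,6-dimethoxyphenyl}(4-methoxyphenyl)methanol (2,3-trans; both carbinol epimers), via aryllithium 16 (not isolated)
Conditions: t-BuLi (2 equiv), THF, −78 °C; then 15, −78 °C; H2O
Reagents that add atoms: none
Why: Bromine–lithium exchange and addition of the aryllithium to the aldehyde form the Ca–ring B bond; the carbinol configuration is irrelevant because this carbon is ionised in step 13, and the low temperature keeps the aryllithium from deprotonating Cc–H. The C3 descriptor changes from R to S only because bromine is replaced by carbon.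

Step 11
Reactants: 17 {2-[(2S,3S)-4-[2-(tert-butyldiphenylsilyloxy)ethyl]-6-methoxy-2-(4-methoxyphenyl)-2,3-dihydro-1-benzofuran-3-yl]-4,6-dimethoxyphenyl}(4-methoxyphenyl)methanol
Product: 18 2-[(2S,3S)-3-{2-[hydroxy(4-methoxyphenyl)methyl]-3,5-dimethoxyphenyl}-6-methoxy-2-(4-methoxyphenyl)-2,3-dihydro-1-benzofuran-4-yl]ethanol (both carbinol epimers)
Conditions: TBAF, THF, 0 °C to rt
Reagents that add atoms: none
Why: Fluoride desilylation under non-acidic conditions, which leave the ionisable diarylmethanol and the Cd–O bond alone.

Step 12
Reactants: 18 2-[(2S,3S)-3-{2-[hydroxy(4-methoxyphenyl)methyl]-3,5-dimethoxyphenyl}-6-methoxy-2-(4-methoxyphenyl)-2,3-dihydro-1-benzofuran-4-yl]ethanol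
Product: 19 2-[(2S,3S)-3-{2-[hydroxy(4-methoxyphenyl)methyl]-3,5-dimethoxyphenyl}-6-methoxy-2-(4-methoxyphenyl)-2,3-dihydro-1-benzofuran-4-yl]acetaldehyde (both carbinol epimers)
Conditions: Cu(MeCN)4OTf, 2,2'-bipyridine, TEMPO, N-methylimidazole (all cat.), MeCN, air, rt
Reagents that add atoms: none
Why: Copper/TEMPO aerobic oxidation is selective for unhindered primary alcohols and should leave the doubly ortho-flanked secondary diarylmethanol; the medium is not acidic, so the carbinol does not ionise, and the sensitive arylacetaldehyde is used at once.

Step 13
Reactants: 19 2-[(2S,3S)-3-{2-[hydroxy(4-methoxyphenyl)methyl]-3,5-dimethoxyphenyl}-6-methoxy-2-(4-methoxyphenyl)-2,3-dihydro-1-benzofuran-4-yl]acetaldehyde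
Product: 21 ampelopsin B pentamethyl ether carrying a formyl group on Cb (Ca S; Cb R; Cc S; Cd S; formyl trans to the Ca aryl group), via enamine 20 (not isolated)
Conditions: (2R,5R)-5-benzyl-2-tert-butyl-3-methylimidazolidin-4-one·TFA (30 mol%), MeCN, 0.01 M, 0 °C to rt
Reagents that add atoms: none
Why: The secondary amine condenses with the arylacetaldehyde to the E-enamine while the acid of the salt ionises the Ca carbinol; the cation, held by the 4-methoxyphenyl group and the ortho and para methoxy groups of ring B and lacking any β-hydrogen, lasts until the enamine carbon Cb captures it, and hydrolysis of the cyclic iminium ion releases 21, the amine and one molecule of water. The closest known reaction is the amine-catalysed SN1-type α-alkylation of aldehydes with diarylmethanols, run here within one molecule. The seven-membered ring closes in a 7-exo-trig mode with the enamine double bond outside the new ring, and both reacting carbons hang from ortho positions of the Cc diarylmethine, so few rotors have to be frozen. Ca is set by the scaffold: in the ring-shaped transition state the 4-methoxyphenyl group on the planar cation takes the side of the new ring away from the Cc–Cd bond, which is the S configuration of the target, and both carbinol epimers of 19 converge on the same cation. Cb is set by the catalyst, whose benzyl group covers the Si face of the enamine so that Ca bonds to the Re face and gives (R)-Cb with the formyl group trans to the Ca aryl group; the anti approach of the two bulky partners prefers the same arrangement, and Cb is erased in step 14 in any case. The step needs Ca to ionise in preference to Cd–O, which should hold because Ca carries two donor arenes and loses water while Cd carries one arene and would lose an aryloxide. It also needs ring closure to beat intermolecular alkylation, which the high dilution and the ortho/ortho arrangement should secure.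

Step 14
Reactants: 21 ampelopsin B pentamethyl ether carrying a formyl group on Cb
Product: 22 ampelopsin B pentamethyl ether (Ca S; Cc S; Cd S)
Conditions: RhCl(PPh3)3 (1.1 equiv), xylene, 130 °C
Reagents that add atoms: none
Why: Tsuji–Wilkinson decarbonylation: oxidative addition of the formyl C–H bond, CO extrusion and C–H reductive elimination replace the formyl group by hydrogen; Cb becomes a CH2 group and Ca, Cc and Cd are not involved.

Step 15
Reactants: 22 ampelopsin B pentamethyl ether
Product: 23 ampelopsin B
Conditions: BBr3 (excess), CH2Cl2, −78 °C to rt; then MeOH, H2O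
Reagents that add atoms: none
Why: Lewis acid cleavage of the five aryl methyl ethers with BBr3, the usual last step for permethylated resveratrol oligomers; the trans dihydrofuran is the thermodynamic arrangement, so any reversible opening at Cd should return the same isomer.

## Compound list

1 | 2-(3,5-dimethoxyphenyl)ethanol | COc1cc(CCO)cc(OC)c1 | starting material
2 | 2-(2-bromo-3,5-dimethoxyphenyl)ethanol | COc1cc(CCO)c(Br)c(OC)c1 | intermediate
3 | tert-butyl[2-(2-bromo-3,5-dimethoxyphenyl)ethoxy]diphenylsilane | COc1cc(CCO[Si](c2ccccc2)(c2ccccc2)C(C)(C)C)c(Br)c(OC)c1 | intermediate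
4 | 2-bromo-3,5-dimethoxybenzaldehyde | COc1cc(C=O)c(Br)c(OC)c1 | starting material
5 | {2-[2-(tert-butyldiphenylsilyloxy)ethyl]-4,6-dimethoxyphenyl}lithium | COc1cc(CCO[Si](c2ccccc2)(c2ccccc2)C(C)(C)C)c([Li])c(OC)c1 | intermediate
6 | (2-bromo-3,5-dimethoxyphenyl){2-[2-(tert-butyldiphenylsilyloxy)ethyl]-4,6-dimethoxyphenyl}methanol, racemic | COc1cc(CCO[Si](c2ccccc2)(c2ccccc2)C(C)(C)C)c(C(O)c2cc(OC)cc(OC)c2Br)c(OC)c1 | intermediate
7 | (2-bromo-3,5-dimethoxyphenyl){2-[2-(tert-butyldiphenylsilyloxy)ethyl]-4,6-dimethoxyphenyl}methanone | COc1cc(CCO[Si](c2ccccc2)(c2ccccc2)C(C)(C)C)c(C(=O)c2cc(OC)cc(OC)c2Br)c(OC)c1 | intermediate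
8 | (2-bromo-3,5-dimethoxyphenyl){2-[2-(tert-butyldiphenylsilyloxy)ethyl]-6-hydroxy-4-methoxyphenyl}methanone | COc1cc(CCO[Si](c2ccccc2)(c2ccccc2)C(C)(C)C)c(C(=O)c2cc(OC)cc(OC)c2Br)c(O)c1 | intermediate
9 | 4-methoxybenzyl chloride | COc1ccc(CCl)cc1 | starting material
10 | (2-bromo-3,5-dimethoxyphenyl){2-[2-(tert-butyldiphenylsilyloxy)ethyl]-4-methoxy-6-(4-methoxybenzyloxy)phenyl}methanone | COc1ccc(COc2cc(OC)cc(CCO[Si](c3ccccc3)(c3ccccc3)C(C)(C)C)c2C(=O)c2cc(OC)cc(OC)c2Br)cc1 | intermediate
11 | hydrazone of ketone 10, E/Z mixture | COc1ccc(COc2cc(OC)cc(CCO[Si](c3ccccc3)(c3ccccc3)C(C)(C)C)c2C(=NN)c2cc(OC)cc(OC)c2Br)cc1 | intermediate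
12 | diaryldiazomethane from 11 (C=N2 in place of C=O of 10) | COc1ccc(COc2cc(OC)cc(CCO[Si](c3ccccc3)(c3ccccc3)C(C)(C)C)c2C(=[N+]=[N-])c2cc(OC)cc(OC)c2Br)cc1 | intermediate
13 | tert-butyl{2-[(2R,3R)-3-(2-bromo-3,5-dimethoxyphenyl)-6-methoxy-2-(4-methoxyphenyl)-2,3-dihydro-1-benzofuran-4-yl]ethoxy}diphenylsilane, 2,3-cis | CC(C)(C)[Si](c1ccccc1)(c1ccccc1)OCCc1cc(OC)cc2c1[C@H](c1cc(OC)cc(OC)c1Br)[C@H](c1ccc(OC)cc1)O2 | intermediate
14 | tert-butyl{2-[(2S,3R)-3-(2-bromo-3,5-dimethoxyphenyl)-6-methoxy-2-(4-methoxyphenyl)-2,3-dihydro-1-benzofuran-4-yl]ethoxy}diphenylsilane, 2,3-trans | CC(C)(C)[Si](c1ccccc1)(c1ccccc1)OCCc1cc(OC)cc2c1[C@H](c1cc(OC)cc(OC)c1Br)[C@@H](c1ccc(OC)cc1)O2 | intermediate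
15 | 4-methoxybenzaldehyde | COc1ccc(C=O)cc1 | starting material
16 | aryllithium from 14 (lithium in place of bromine, configuration unchanged) | CC(C)(C)[Si](c1ccccc1)(c1ccccc1)OCCc1cc(OC)cc2c1[C@H](c1cc(OC)cc(OC)c1[Li])[C@@H](c1ccc(OC)cc1)O2 | intermediate
17 | {2-[(2S,3S)-4-[2-(tert-butyldiphenylsilyloxy)ethyl]-6-methoxy-2-(4-methoxyphenyl)-2,3-dihydro-1-benzofuran-3-yl]-4,6-dimethoxyphenyl}(4-methoxyphenyl)methanol, 2,3-trans, both carbinol epimers | CC(C)(C)[Si](c1ccccc1)(c1ccccc1)OCCc1cc(OC)cc2c1[C@H](c1cc(OC)cc(OC)c1C(O)c1ccc(OC)cc1)[C@@H](c1ccc(OC)cc1)O2 | intermediate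
18 | 2-[(2S,3S)-3-{2-[hydroxy(4-methoxyphenyl)methyl]-3,5-dimethoxyphenyl}-6-methoxy-2-(4-methoxyphenyl)-2,3-dihydro-1-benzofuran-4-yl]ethanol, both carbinol epimers | OCCc1cc(OC)cc2c1[C@H](c1cc(OC)cc(OC)c1C(O)c1ccc(OC)cc1)[C@@H](c1ccc(OC)cc1)O2 | intermediate
19 | 2-[(2S,3S)-3-{2-[hydroxy(4-methoxyphenyl)methyl]-3,5-dimethoxyphenyl}-6-methoxy-2-(4-methoxyphenyl)-2,3-dihydro-1-benzofuran-4-yl]acetaldehyde, both carbinol epimers | O=CCc1cc(OC)cc2c1[C@H](c1cc(OC)cc(OC)c1C(O)c1ccc(OC)cc1)[C@@H](c1ccc(OC)cc1)O2 | intermediate
20 | E-enamine of aldehyde 19 with (2R,5R)-5-benzyl-2-tert-butyl-3-methylimidazolidin-4-one | CN1C(=O)[C@@H](Cc2ccccc2)N(/C=C/c2cc(OC)cc3c2[C@H](c2cc(OC)cc(OC)c2C(O)c2ccc(OC)cc2)[C@@H](c2ccc(OC)cc2)O3)[C@H]1C(C)(C)C | intermediate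
21 | ampelopsin B pentamethyl ether with a formyl group on Cb (Ca S, Cb R, Cc S, Cd S; formyl trans to the Ca aryl group) | COc1ccc([C@@H]2[C@@H](C=O)c3cc(OC)cc4c3[C@H](c3cc(OC)cc(OC)c32)[C@@H](c2ccc(OC)cc2)O4)cc1 | intermediate
22 | ampelopsin B pentamethyl ether (Ca S, Cc S, Cd S) | COc1ccc([C@@H]2Cc3cc(OC)cc4c3[C@H](c3cc(OC)cc(OC)c32)[C@@H](c2ccc(OC)cc2)O4)cc1 | intermediate
23 | ampelopsin B | Oc1ccc([C@@H]2Cc3cc(O)cc4c3[C@H](c3cc(O)cc(O)c32)[C@@H](c2ccc(O)cc2)O4)cc1 | target

## Step count and least certain steps

Total steps: 15. Longest linear sequence: 15 steps (1 to 23); compounds 4, 9 and 15 enter as purchased.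

**Step 13 (key step).** The enamine of an arylacetaldehyde is conjugated and only moderately nucleophilic, and the Ca cation is less stabilised than the cations of the intermolecular precedent. Ionisation may therefore need more acid than the catalyst salt supplies, and at that point self-condensation of the aldehyde, intermolecular Friedel–Crafts alkylation or opening at Cd would compete. Poor facial selectivity at Ca is the second risk, since it rests on the conformational preference of a seven-membered transition state.

Fallback: keep the Ca–Cb bond but replace the catalytic enamine by a stoichiometric enol silane. Aldehyde 19 is treated with TBSOTf and Et3N to give the bis-silyl compound F1 (silyl enol ether on the arm, silyl ether on the carbinol). A Lewis acid (BF3·OEt2 or catalytic TMSOTf, CH2Cl2, −78 °C) then ionises the diarylmethyl silyl ether and the enol silane closes the ring, a Mukaiyama-type SN1 alkylation. The route is rejoined at 21; any Cb epimer is levelled in step 14.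

**Step 7.** Condensation at a benzophenone with three ortho substituents may be very slow or stop short, and long heating with hydrazine may begin to cleave the silyl ether.

Fallback: change the order so that the carbonyl is attacked while it is less hindered and activated by the neighbouring phenol. Phenol 8 is condensed with hydrazine to the hydroxy hydrazone F2, and the phenoxide of F2 is then alkylated with 9 (K2CO3, DMF, rt), the weakly nucleophilic hydrazone nitrogen being left alone. The route is rejoined at 11.

**Step 8.** Three things may go wrong: competing insertion into the CH2 next to the silyloxy group (giving an indane), azine formation from the hindered diazo compound, or low enantioselectivity with a carbene more crowded than those of the precedent. In the following step 9, proton loss from the open cation could also erode the enantiomeric purity.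

Fallback: build the heterocycle as a benzofuran and reduce it, bypassing steps 6 to 9. Phenol 8 is acylated with 4-methoxybenzoyl chloride to the aryl ester F3. An intramolecular McMurry ketone–ester coupling (TiCl3, Zn, DME, reflux) gives the 2,3-diarylbenzofuran F4. Ionic hydrogenation (Et3SiH, TFA) gives the racemic trans-dihydrobenzofuran F5, whose enantiomers are separated on a chiral stationary phase. The route is rejoined at 14, at the cost of half the material.

**Step 14.** After CO extrusion the benzylic alkyl–rhodium hydride may undergo β-hydride elimination toward Ca instead of reductive elimination. That would give the Ca=Cb alkene and destroy the Ca stereocentre. Oxidative addition to the hindered α-branched aldehyde may also be slow.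

Fallback: remove the carbon as CO2 by a radical path. Aldehyde 21 is oxidised (Pinnick oxidation: NaClO2, NaH2PO4, 2-methyl-2-butene, t-BuOH/H2O) to the carboxylic acid F6. This is coupled with N-hydroxypyridine-2-thione (DCC) to the thiohydroxamate ester F7. Barton reductive decarboxylation (t-BuSH, visible light, rt) then passes through the benzylic Cb radical and gives the CH2 group. The route is rejoined at 22.

## Further compounds

F1 | step 13 | bis(tert-butyldimethylsilyl) derivative of 19: silyl enol ether of the aldehyde (E/Z mixture) and silyl ether of the carbinol | CC(C)(C)[Si](C)(C)OC=Cc1cc(OC)cc2c1[C@H](c1cc(OC)cc(OC)c1C(O[Si](C)(C)C(C)(C)C)c1ccc(OC)cc1)[C@@H](c1ccc(OC)cc1)O2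
F2 | step 7 | hydrazone of hydroxy ketone 8 | COc1cc(CCO[Si](c2ccccc2)(c2ccccc2)C(C)(C)C)c(C(=NN)c2cc(OC)cc(OC)c2Br)c(O)c1
F3 | step 8 | 4-methoxybenzoate ester of phenol 8 | COc1ccc(C(=O)Oc2cc(OC)cc(CCO[Si](c3ccccc3)(c3ccccc3)C(C)(C)C)c2C(=O)c2cc(OC)cc(OC)c2Br)cc1
F4 | step 8 | {2-[3-(2-bromo-3,5-dimethoxyphenyl)-6-methoxy-2-(4-methoxyphenyl)-1-benzofuran-4-yl]ethoxy}(tert-butyl)diphenylsilane | COc1ccc(-c2oc3cc(OC)cc(CCO[Si](c4ccccc4)(c4ccccc4)C(C)(C)C)c3c2-c2cc(OC)cc(OC)c2Br)cc1
F5 | step 8 | racemic 2,3-trans-dihydrobenzofuran (14 and its enantiomer) | CC(C)(C)[Si](c1ccccc1)(c1ccccc1)OCCc1cc(OC)cc2c1[C@H](c1cc(OC)cc(OC)c1Br)[C@@H](c1ccc(OC)cc1)O2.CC(C)(C)[Si](c1ccccc1)(c1ccccc1)OCCc1cc(OC)cc2c1[C@@H](c1cc(OC)cc(OC)c1Br)[C@H](c1ccc(OC)cc1)O2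
F6 | step 14 | carboxylic acid from 21 (CO2H on Cb in place of CHO) | COc1ccc([C@@H]2[C@@H](C(=O)O)c3cc(OC)cc4c3[C@H](c3cc(OC)cc(OC)c32)[C@@H](c2ccc(OC)cc2)O4)cc1
F7 | step 14 | 2-thioxopyridin-1(2H)-yl ester of acid F6 | COc1ccc([C@@H]2[C@@H](C(=O)On5ccccc5=S)c3cc(OC)cc4c3[C@H](c3cc(OC)cc(OC)c32)[C@@H](c2ccc(OC)cc2)O4)cc1
A1 | alternative 1 | diyne with ethynyl on Cc and (triisopropylsilyloxy)ethynyl on Ca | COc1ccc([C@@H](C#CO[Si](C(C)C)(C(C)C)C(C)C)Cc2cc(OC)cc3c2[C@H](C#C)[C@@H](c2ccc(OC)cc2)O3)cc1
A2 | alternative 1 | ethoxyacetylene | CCOC#C
A3 | alternative 1 | ampelopsin B with ring B as ethyl and triisopropylsilyl ethers and the other phenols as methyl ethers | COc1ccc([C@@H]2Cc3cc(OC)cc4c3[C@H](c3cc(OCC)cc(O[Si](C(C)C)(C(C)C)C(C)C)c32)[C@@H](c2ccc(OC)cc2)O4)cc1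
A4 | alternative 2 | bis-deoxy ampelopsin B trimethyl ether (no oxygen at the two remote positions) | COc1ccc([C@@H]2Cc3cccc4c3[C@H](c3cccc(OC)c32)[C@@H](c2ccc(OC)cc2)O4)cc1
A5 | alternative 2 | ampelopsin B tri-O-methyl ether with the two remote phenols free | COc1ccc([C@@H]2Cc3cc(O)cc4c3[C@H](c3cc(O)cc(OC)c32)[C@@H](c2ccc(OC)cc2)O4)cc1
A6 | alternative 3 | methyl 5,7-dimethoxy-2-oxo-2,3-dihydro-1H-indene-1-carboxylate (racemic) | COC(=O)C1C(=O)Cc2cc(OC)cc(OC)c21
A7 | alternative 3 | 3,5-dimethoxy-2-(trimethylsilyl)phenyl trifluoromethanesulfonate | COc1cc(OC)c([Si](C)(C)C)c(OS(=O)(=O)C(F)(F)F)c1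
A8 | alternative 3 | 3,5-dimethoxybenzyne | COC1=CC#CC(OC)=C1
A9 | alternative 3 | tetramethoxy dibenzosuberone with ketone at Ca and methyl ester on Cc (racemic) | COC(=O)C1c2cc(OC)cc(OC)c2C(=O)Cc2cc(OC)cc(OC)c21
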